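## Structural features

Eryvarin Q (28) is an achiral 2-arylbenzofuran-3-carbaldehyde: the benzofuran (ring A fused to the furan ring C) carries a formyl group on C3 and, on C2, a second benzene ring (ring B) attached through C1'. Ring A has a hydroxyl on C6 and a prenyl (3-methylbut-2-enyl) group on C7, a carbon flanked by the furan oxygen (through C7a) and the C6 oxygen. Ring B is a resorcinol with hydroxyls on C2' and C4', a prenyl group on C5' and the link to C2 on C1'. There is no stereocentre, so every selectivity question is regiochemical. The fragile groups are the two trisubstituted alkenes, each ortho to a phenol (acid closes them to 2,2-dimethylchromans; halogen electrophiles, oxidants and hydrogenation destroy them), the oxidisable electron-rich phenol rings, and the aldehyde, which lies next to the 2'-hydroxyl. The real difficulty is to place each prenyl group on one defined carbon of a resorcinol nucleus (C5' and not C3' in ring B; C7 between two oxygens in ring A) and to build the 2-aryl-3-formylfuran without exposing the prenylphenols to strong acid or strong electrophiles. The key step exploits the 1',2',4',5' pattern of ring B: C2'(O)–C3'–C4'(O)–C5'(prenyl) is the backbone of a γ-prenylated acetoacetate in its bis-silyl dienol form, and C6'–C1'(acyl) is an acetylenic ketone, so ring B can be formed already aromatic with the acetyl carbon that becomes C2 of the furan in place. The acetyl methyl then becomes C3, an orthoformate carbon becomes the formyl group, and ring A is attached through an N–O bond that later delivers O1–C2 and C3–C3a.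

## Logic of the disconnections

**28 to 26.** Cut: three O–Si bonds and the two C–OMe bonds of an acetal (functional-group level only). Reason: the free ortho-prenylphenols and the aldehyde are the groups least tolerant of acylating agents, bases and acids, so they are unveiled last. Gain: every earlier intermediate is neutral, lipophilic and resistant to oxidation. Demand: the last step may use only fluoride and weak aqueous acid.

**26 to 23.** Cut: O1–C2 and C3–C3a of the furan. Reason: both bonds can come from one precursor in which ring A is held on the ring B side chain by an N–O bond; a [3,3] shift turns that weak bond into C3–C3a and the freed phenol oxygen becomes O1. Gain: the benzofuran disappears and two benzene derivatives joined by a C=N–O link remain. Demand: an enolisable CH2 on one side of the C=N only (true for 23), one free ortho carbon on ring A only (C7 is blocked by prenyl), and an activation mild enough for silyl ethers, alkenes and the acetal.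

**23 to 14 and 22.** Cut: the C=N bond. Reason: condensation of a ketone with an O-arylhydroxylamine is the natural point of convergence. Gain: two fragments of similar size, each with one arene. Demand: the nitrogen must attack the crowded aryl ketone and not the masked aldehyde, which requires a buffered, non-ionising medium.

**14 to 12 (through 13).** Cut: the C–C bond between the methylene carbon (future C3) and the acetal carbon (future formyl carbon). Reason: the one-carbon unit is best added while the molecule is small, at the only nucleophilic carbon of a methyl ketone, and not by electrophilic substitution on the finished prenylated biaryl. Gain: return to an aryl methyl ketone. Demand: C-selective homologation at the acetal oxidation level without a free enolate next to the 2'-silyl ether.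

**12 to 11.** Cut: two O–Si bonds. Reason: the 2'-oxygen must be blocked so that it cannot close onto the formyl equivalent, and both phenols must survive acylation. Gain: the unprotected product of the ring synthesis. Demand: silylation of a chelated phenol without enol silylation of the ketone.

**11 to 7 and 8 (key).** Cut: C1'–C2' and C5'–C6' of ring B. Reason: these two bonds separate an electron-rich four-carbon diene carrying both oxygens and the prenyl group from a two-carbon acetylenic ketone carrying the acetyl group, so a cycloaddition followed by loss of a silyl ether gives the arene directly. Gain: a benzene ring with four different substituents becomes two acyclic compounds, and the C5'/C3' prenyl problem becomes the position of an alkyl group on an open chain. Demand: head-to-tail orientation, an outward-pointing prenyl chain on the diene terminus, and aromatisation without strong acid.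

**7 to 5 to 4.** Cut: the two O–Si bonds, one after the other. Reason: the diene is the doubly silylated dienol of a β-keto ester. Gain: a stable, distillable keto ester. Demand: γ-deprotonation for the second silylation, with the alkyl chain trans to C2 in the new double bond.

**4 to 1 and 2.** Cut: the C4–C5 bond of the keto ester. Reason: this is the bond that decides where the prenyl group will sit in ring B. Gain: two bulk chemicals. Demand: alkylation at the γ carbon and not the α carbon, hence the dianion.

**22 to 20 (through 21).** Cut: the O–N bond. Reason: a phenoxide can be aminated on oxygen by an electrophilic NH2 source, so ring A needs no halide or boron handle. Gain: a simple mono-protected resorcinol. Demand: clean N-attack by a hindered phenoxide and a protecting group that is stable to it.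

**20 to 19 to 18.** Cut: one O–Si bond, then two acetal C–O bonds. Reason: the two oxygens of the symmetrical diol must be differentiated, one for amination and one for late fluoride release. Gain: a symmetrical intermediate. Demand: a statistical mono-silylation (run with recycling) and acetal removal that spares the prenyl group.

**18 to 16 and 2; 16 to 15.** Cut: the aryl C2–CH2 bond, then two O–CH2 bonds. Reason: two acetal ethers direct metalation to the carbon between them, the only reliable way to place a substituent there. Gain: the parent diphenol. Demand: SN2 (linear) allylation of the aryl-metal species.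

## Other disconnections considered

**Alternative 1:** The cut goes through the furan at O1–C2 and C3–C3a and leads to the O-aryl ketoxime ether A2. In the forward step, N-trifluoroacetylation of A2 gives an ene-hydroxylamine, a [3,3] shift breaks N–O and forms C3–C3a, and the freed phenol adds to the imine carbon and expels trifluoroacetamide to give the benzofuran acetal A1.
- In its favour: it is convergent, metal-free and runs near room temperature; the site of C–C bond formation on ring A is fixed because C7 is blocked; the formyl carbon travels as an acetal, so no electrophilic formylation of a prenylated biaryl is needed.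
- Against it as the strategy-bearing step: it only joins two finished arenes and does not say how the ring B ketone with its 1',2',4',5' pattern is obtained. The obvious source, C-prenylation of commercial 2,4-dihydroxyacetophenone A3, would attack C3' as well as C5' and turn the main regiochemical problem into a separation. It also needs an O-arylhydroxylamine of limited shelf life and a condensation at a crowded ketone.
- Comparison: on the furan-forming event the two plans are equal, because the chosen route uses exactly this closure in steps 12 and 13 (A2 and A1 are the same compounds as 23 and 26). A plan resting on this step alone, with ring B taken from A3, would be about two steps shorter, which is a point in its favour. It would give up the control over the C5' prenyl position that the chosen key step provides. Mechanistically it is a pericyclic N–O cleavage on a fully elaborated substrate, while the chosen key step is a cycloaddition on small fragments early in the route, where a failure costs little material.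

**Alternative 2:** Ring B is cut at C1'–C6' and C3'–C4' at the dihydroresorcinol oxidation level. In the forward step, keto ester 1 adds through its central carbon to methyl 2-prenylacrylate A5 (Michael addition), and the acetyl methyl then condenses with the acrylate ester (Claisen-type closure) to give the cyclohexane-1,3-dione A4. Dehydrogenation would then give methyl 2,4-dihydroxy-5-prenylbenzoate A6.
- In its favour: cheap alkoxide chemistry under thermodynamic control and no moisture-sensitive silyl diene. The prenyl position is fixed by the acrylate substituent, so on regiocontrol it is the equal of the chosen plan. The ring-forming step itself is probably the more robust and scalable of the two.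
- Against it here: A4 is one oxidation level below the arene. The usual dehydrogenation methods (halogenation and elimination, iodine in methanol, Pd/C at high temperature, Hg(OAc)2, quinones) are all doubtful next to a trisubstituted alkene that can be halo-etherified, isomerised, reduced by hydrogen transfer or cyclised onto the enol oxygen. A5 must be prepared first, and A6 is an ester, so conversion to the methyl ketone needed for the furan requires protection, an N-methoxy-N-methylamide or similar, and methyl addition.
- Comparison: the chosen cycloaddition uses an alkyne, so the adduct is already at the arene oxidation level and carries the acetyl group. The alternative would be longer by roughly four steps and puts its risk in an oxidation of a prenylated intermediate. Mechanistically it is a reversible ionic Michael–Claisen sequence, against a cycloaddition whose orientation is set by frontier-orbital polarisation.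

**Alternative 3:** Ring A is the ring built from open-chain precursors, cut at C4–C5 and C3a–C7a. In the forward step, the 2-prenyl bis(silyloxy)diene A8 (from α-prenylation of keto ester 1 with 2 and double silylation) adds to 1,1-dimethoxybut-3-yn-2-one A9, and loss of methoxytrimethylsilane gives the keto acetal A7. In A7 the ketone carbon is the future C3 and the acetal carbon the future formyl group.
- In its favour: it is the same reaction class as the chosen key step, and the diene terminus is an unsubstituted CH2, so the cycloaddition should be faster and cleaner than with the 4-substituted diene 7; on this point the alternative is better. It also places the C7 prenyl group between two oxygens without ortho-metalation, acetal protection or a statistical mono-silylation, because the chelated and the free hydroxyl of A7 differ intrinsically; this is better than steps 7–10 of the chosen route. The formyl carbon is present from the start.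
- Against it here: A9 is a less common and less stable ynone that must be prepared. The furan must then be closed by forming O1–C2 and C2–C3 from a ring B benzylic unit. That means O-benzylation of the hindered chelated hydroxyl and a base-mediated intramolecular aldol-type condensation of an electron-rich, non-acidified benzyl ether onto a ketone flanked by an acetal, where strong base invites a [1,2]-Wittig shift. Ring B, with its C5'/C3' prenyl problem, would still have to come from substitution chemistry.
- Comparison: both plans use one cycloaddition for one resorcinol ring. The chosen plan uses it on ring B, whose pattern is the harder one to reach by substitution, and relies on a well-precedented N–O tether for the furan. The alternative solves ring A elegantly but leaves the harder ring and a weakly precedented furan closure. The step counts would be similar.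

Key step: step 4

Assumption: reagents that are not shelf-stable (the silyl diene 7 and O-(mesitylsulfonyl)hydroxylamine, MSH) are prepared fresh and used at once, MSH only as a solution; "prenyl" means 3-methylbut-2-enyl throughout.

## Route

**Step 1**
Reactants: 1 methyl acetoacetate (methyl 3-oxobutanoate); 2 prenyl bromide (1-bromo-3-methylbut-2-ene)
Product: 4 methyl 7-methyl-3-oxooct-6-enoate, via sodium lithium dianion of methyl acetoacetate 3 (not isolated)
Conditions: NaH, THF, 0 °C; n-BuLi, 0 °C; then 2, 0 °C → rt; 1 M HCl
Reagents that add atoms: none
Why: Acetoacetate dianion alkylation: the second deprotonation creates the more basic γ-carbanion, which displaces the primary allylic bromide by SN2 at its unsubstituted terminus, so the prenyl group ends on C4 of the keto ester and the α-carbon stays free.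

**Step 2**
Reactants: 4 methyl 7-methyl-3-oxooct-6-enoate
Product: 5 methyl 7-methyl-3-(trimethylsilyloxy)octa-2,6-dienoate (2E/2Z mixture)
Conditions: Me3SiCl, Et3N, hexane, rt
Reagents that add atoms: chlorotrimethylsilane, C[Si](C)(C)Cl
Why: Silyl enol ether formation from the strongly enolised β-keto ester under soft enolisation; the geometry of this C2=C3 bond does not matter because it becomes the C2–C3 single bond of the diene.

**Step 3**
Reactants: 5 methyl 7-methyl-3-(trimethylsilyloxy)octa-2,6-dienoate
Product: 7 (3Z)-1-methoxy-7-methyl-1,3-bis(trimethylsilyloxy)octa-1,3,6-triene (C1=C2 geometry mixed), via lithium trienolate 6 (not isolated)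
Conditions: LiN(i-Pr)2, THF, −78 °C; Me3SiCl, −78 °C → rt; hexane, filtration, no aqueous work-up
Reagents that add atoms: chlorotrimethylsilane, C[Si](C)(C)Cl
Why: Kinetic γ-deprotonation of the vinylogous ester and O-silylation of the extended enolate is the standard preparation of 1-alkoxy-1,3-bis(silyloxy)dienes; the new C3=C4 bond should form mainly with the alkyl chain trans to C2 (3Z), the geometry that can reach the s-cis conformation and cannot undergo a 1,5-hydrogen shift, and the moisture-sensitive diene is used crude.

**Step 4**
Reactants: 7 (3Z)-1-methoxy-7-methyl-1,3-bis(trimethylsilyloxy)octa-1,3,6-triene (1.3 equiv); 8 but-3-yn-2-one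
Product: 11 1-[2,4-dihydroxy-5-(3-methylbut-2-enyl)phenyl]ethanone, via cyclohexa-1,4-diene cycloadduct 9 (not isolated), via aryl trimethylsilyl ether 10 (not isolated)
Conditions: PhMe, 0 → 70 °C; evaporate; K2CO3 (cat.), MeOH, 0 °C; pH 7 phosphate buffer
Reagents that add atoms: none
Why: This is the Diels–Alder aromatisation of a 1-alkoxy-1,3-bis(silyloxy)diene with an acetylenic ketone, the established route to 4-acylresorcinols and 2,4-dihydroxybenzoates. The HOMO of 7 has its largest coefficient at C4 and the LUMO of 8 at the β-carbon, so C4 bonds to the alkyne CH (C5'–C6') and the ketene acetal carbon to the acyl-bearing carbon (C1'–C2'), either through an asynchronous suprafacial [4+2] transition state or, at the stepwise limit, by Michael addition followed by 6-exo-trig closure of the allenolate α-carbon onto the oxocarbenium carbon; both paths give the same adduct 9. The one new ring is therefore closed by cycloaddition, and because the dienophile is an alkyne the adduct is already at the arene oxidation level: the mixed silyl methyl ketal at C2' collapses to a carbonyl with loss of methoxytrimethylsilane and the doubly allylic C5'–H enolises to the hydrogen-bonded 2'-phenol 10. Mild basic methanolysis then cleaves the remaining aryl silyl ether, pushes any uncollapsed adduct through the same sequence and avoids the acid that could close the 5'-prenyl group onto the 4'-hydroxyl. No stereocentre is created in the product, since both sp3 carbons of 9 are lost on aromatisation and its diastereomer mixture is irrelevant. The selectivity required is regiochemical (prenyl on C5', not C3'); it is fixed beforehand by the γ-alkylation of step 1 and is carried into the ring by the head-to-tail orientation of the polarised partners, while the 3Z geometry keeps the prenyl chain outside the diene. Leaving out any Lewis acid suppresses the formal [3+3] and Mukaiyama–Michael modes, and the isolated prenyl alkene is a far poorer reaction partner for the ynone than the siloxydiene.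

**Step 5**
Reactants: 11 1-[2,4-dihydroxy-5-(3-methylbut-2-enyl)phenyl]ethanone
Product: 12 1-[5-(3-methylbut-2-enyl)-2,4-bis(triisopropylsilyloxy)phenyl]ethanone
Conditions: i-Pr3SiOTf, 2,6-lutidine, CH2Cl2, 0 °C → rt
Reagents that add atoms: triisopropylsilyl trifluoromethanesulfonate, CC(C)[Si](OS(=O)(=O)C(F)(F)F)(C(C)C)C(C)C
Why: Silylation of both phenols with a silyl triflate and a hindered pyridine base, which is reactive enough for the chelated 2'-hydroxyl but too weakly basic to turn the methyl ketone into its enol silane; the bulky silyl ethers survive the later enolisation, condensation and acylation and keep the 2'-oxygen from closing onto the formyl equivalent.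

**Step 6**
Reactants: 12 1-[5-(3-methylbut-2-enyl)-2,4-bis(triisopropylsilyloxy)phenyl]ethanone
Product: 14 3,3-dimethoxy-1-[5-(3-methylbut-2-enyl)-2,4-bis(triisopropylsilyloxy)phenyl]propan-1-one, via trimethylsilyl enol ether 13 (not isolated)
Conditions: Me3SiOTf (1.4 equiv), i-Pr2NEt (1.2 equiv), CH2Cl2, 0 °C; HC(OMe)3, −78 → −40 °C; sat. aq. NaHCO3
Reagents that add atoms: trimethyl orthoformate, COC(OC)OC
Why: Soft enolisation gives enol silane 13, which adds to the dimethoxycarbenium ion released from the orthoformate by the residual silyl triflate (Mukaiyama-type addition to an orthoester) to give the β-keto acetal; the enol silane is far more nucleophilic than the prenyl alkene or the acyl-deactivated arene, and no free enolate is formed that could trigger silyl migration from the 2'-oxygen.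

**Step 7**
Reactants: 15 resorcinol (benzene-1,3-diol)
Product: 16 1,3-bis(methoxymethoxy)benzene
Conditions: MeOCH2Cl, i-Pr2NEt, CH2Cl2, 0 °C → rt
Reagents that add atoms: chloromethyl methyl ether, COCCl
Why: Williamson-type O-alkylation of both phenols; the two acetal ethers are chosen because together they direct metalation to the carbon between them.

**Step 8**
Reactants: 16 1,3-bis(methoxymethoxy)benzene; 2 prenyl bromide (1-bromo-3-methylbut-2-ene)
Product: 18 1,3-bis(methoxymethoxy)-2-(3-methylbut-2-enyl)benzene, via [2,6-bis(methoxymethoxy)phenyl]lithium 17 (not isolated)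
Conditions: n-BuLi, THF, 0 °C → rt; CuBr·SMe2 (10 mol%), 2, −78 °C → rt
Reagents that add atoms: none
Why: Directed ortho-metalation: both acetal oxygens coordinate the base and lithiation occurs at C2, and copper-catalysed substitution of the primary allylic bromide gives the linear (SN2) prenyl arene, which fixes the prenyl group between the two oxygens.

**Step 9**
Reactants: 18 1,3-bis(methoxymethoxy)-2-(3-methylbut-2-enyl)benzene
Product: 19 2-(3-methylbut-2-enyl)benzene-1,3-diol
Conditions: HCl (0.5 M) in MeOH, rt → 40 °C; NaHCO3
Reagents that add atoms: none
Why: Acid-catalysed transacetalisation to methanol frees both phenols as dimethoxymethane; dilute acid and moderate temperature are used because stronger acid would add a phenol across the prenyl alkene.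

**Step 10**
Reactants: 19 2-(3-methylbut-2-enyl)benzene-1,3-diol
Product: 20 2-(3-methylbut-2-enyl)-3-(triisopropylsilyloxy)phenol
Conditions: i-Pr3SiCl (0.5 equiv), imidazole, DMF, 0 °C → rt; excess 19 recovered
Reagents that add atoms: chlorotriisopropylsilane, CC(C)[Si](Cl)(C(C)C)C(C)C
Why: Statistical mono-silylation of a symmetrical diol, run with the silyl chloride as the limiting reagent so that the mono-ether should dominate over the bis-ether; unreacted diol is recycled.

**Step 11**
Reactants: 20 2-(3-methylbut-2-enyl)-3-(triisopropylsilyloxy)phenol
Product: 22 O-[2-(3-methylbut-2-enyl)-3-(triisopropylsilyloxy)phenyl]hydroxylamine, via sodium phenolate 21 (not isolated)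
Conditions: NaH, THF–DMF, 0 °C; then MSH (CH2Cl2 solution), 0 °C
Reagents that add atoms: O-(mesitylsulfonyl)hydroxylamine (MSH), Cc1cc(C)c(S(=O)(=O)ON)c(C)c1
Why: Electrophilic amination of a phenoxide: the oxygen attacks the nitrogen of the O-sulfonylhydroxylamine and expels the sulfonate, a known route to electron-rich O-arylhydroxylamines; the silyl ether and the alkene are inert to the reagent at 0 °C and the product is used without storage.

**Step 12**
Reactants: 14 3,3-dimethoxy-1-[5-(3-methylbut-2-enyl)-2,4-bis(triisopropylsilyloxy)phenyl]propan-1-one; 22 O-[2-(3-methylbut-2-enyl)-3-(triisopropylsilyloxy)phenyl]hydroxylamine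
Product: 23 3,3-dimethoxy-1-[5-(3-methylbut-2-enyl)-2,4-bis(triisopropylsilyloxy)phenyl]propan-1-one O-[2-(3-methylbut-2-enyl)-3-(triisopropylsilyloxy)phenyl]oxime (E/Z mixture at C=N)
Conditions: pyridinium p-toluenesulfonate (0.2 equiv), pyridine–EtOH, 3 Å MS, 50 °C
Reagents that add atoms: none
Why: Oxime ether formation by condensation of the α-effect amine with the ketone; in a pyridine-buffered medium the dimethyl acetal cannot ionise, so the nitrogen is directed to the ketone carbon, and both C=N isomers are usable because the geometry is erased in step 13.

**Step 13**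
Reactants: 23 O-aryl ketoxime ether (E/Z mixture)
Product: 26 3-(dimethoxymethyl)-7-(3-methylbut-2-enyl)-2-[5-(3-methylbut-2-enyl)-2,4-bis(triisopropylsilyloxy)phenyl]-6-(triisopropylsilyloxy)-1-benzofuran, via N-trifluoroacetyl ene-hydroxylamine 24 (not isolated), via 2-trifluoroacetamido-2,3-dihydrobenzofuran 25 (not isolated)
Conditions: (CF3CO)2O, DMAP, CH2Cl2, 0 °C → rt
Reagents that add atoms: none
Why: N-Trifluoroacetylation acidifies the α-hydrogens and DMAP forms ene-hydroxylamine 24, whose [3,3] sigmatropic shift (the oxygen analogue of the Fischer indole synthesis) breaks the weak N–O bond and forms C3–C3a at the only free ortho carbon of ring A; rearomatisation, 5-exo-trig addition of the phenol to the N-acylimine (25) and loss of trifluoroacetamide, assisted by the electron-rich ring B on C2, give the benzofuran. The ketone has one enolisable side and C7 is blocked by prenyl, so both regiochemical questions are settled by the substrate, and any acetal lost on work-up becomes the aldehyde that step 14 makes anyway.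

**Step 14**
Reactants: 26 tris(triisopropylsilyl) benzofuran dimethyl acetal
Product: 28 eryvarin Q (2-[2,4-dihydroxy-5-(3-methylbut-2-enyl)phenyl]-6-hydroxy-7-(3-methylbut-2-enyl)-1-benzofuran-3-carbaldehyde), via triphenol dimethyl acetal 27 (not isolated)
Conditions: Bu4NF, AcOH, THF, 0 °C; then 10% aq. citric acid, rt
Reagents that add atoms: water, O
Why: Fluoride cleaves the three aryl silyl ethers under acetic acid buffering, and the heteroaryl acetal, now strongly activated by O1 and the free phenols, is hydrolysed by weak aqueous acid that should leave the ortho-prenylphenols uncyclised.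

## Compound list

1 | methyl acetoacetate (methyl 3-oxobutanoate) | CC(=O)CC(=O)OC | starting material
2 | prenyl bromide (1-bromo-3-methylbut-2-ene) | CC(C)=CCBr | starting material
3 | sodium lithium dianion of methyl acetoacetate | [Li+].[Na+].C=C([O-])C=C([O-])OC | intermediate
4 | methyl 7-methyl-3-oxooct-6-enoate | COC(=O)CC(=O)CCC=C(C)C | intermediate
5 | methyl 7-methyl-3-(trimethylsilyloxy)octa-2,6-dienoate (2E/2Z mixture) | COC(=O)C=C(CCC=C(C)C)O[Si](C)(C)C | intermediate
6 | lithium (3Z)-1-methoxy-7-methyl-3-(trimethylsilyloxy)octa-1,3,6-trien-1-olate | [Li+].COC([O-])=C/C(O[Si](C)(C)C)=C/CC=C(C)C | intermediate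
7 | (3Z)-1-methoxy-7-methyl-1,3-bis(trimethylsilyloxy)octa-1,3,6-triene (C1=C2 geometry mixed) | COC(O[Si](C)(C)C)=C/C(O[Si](C)(C)C)=C/CC=C(C)C | intermediate
8 | but-3-yn-2-one | CC(=O)C#C | starting material
9 | 1-[6-methoxy-3-(3-methylbut-2-enyl)-4,6-bis(trimethylsilyloxy)cyclohexa-1,4-dien-1-yl]ethanone (racemic; diastereomer mixture) | CC(=O)C1=CC(CC=C(C)C)C(O[Si](C)(C)C)=CC1(OC)O[Si](C)(C)C | intermediate
10 | 1-[2-hydroxy-5-(3-methylbut-2-enyl)-4-(trimethylsilyloxy)phenyl]ethanone | CC(=O)c1cc(CC=C(C)C)c(O[Si](C)(C)C)cc1O | intermediate
11 | 1-[2,4-dihydroxy-5-(3-methylbut-2-enyl)phenyl]ethanone | CC(=O)c1cc(CC=C(C)C)c(O)cc1O | intermediate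
12 | 1-[5-(3-methylbut-2-enyl)-2,4-bis(triisopropylsilyloxy)phenyl]ethanone | CC(=O)c1cc(CC=C(C)C)c(O[Si](C(C)C)(C(C)C)C(C)C)cc1O[Si](C(C)C)(C(C)C)C(C)C | intermediate
13 | trimethyl({1-[5-(3-methylbut-2-enyl)-2,4-bis(triisopropylsilyloxy)phenyl]ethenyl}oxy)silane | C=C(O[Si](C)(C)C)c1cc(CC=C(C)C)c(O[Si](C(C)C)(C(C)C)C(C)C)cc1O[Si](C(C)C)(C(C)C)C(C)C | intermediate
14 | 3,3-dimethoxy-1-[5-(3-methylbut-2-enyl)-2,4-bis(triisopropylsilyloxy)phenyl]propan-1-one | COC(OC)CC(=O)c1cc(CC=C(C)C)c(O[Si](C(C)C)(C(C)C)C(C)C)cc1O[Si](C(C)C)(C(C)C)C(C)C | intermediate
15 | resorcinol (benzene-1,3-diol) | Oc1cccc(O)c1 | starting material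
16 | 1,3-bis(methoxymethoxy)benzene | COCOc1cccc(OCOC)c1 | intermediate
17 | [2,6-bis(methoxymethoxy)phenyl]lithium | [Li]c1c(OCOC)cccc1OCOC | intermediate
18 | 1,3-bis(methoxymethoxy)-2-(3-methylbut-2-enyl)benzene | COCOc1cccc(OCOC)c1CC=C(C)C | intermediate
19 | 2-(3-methylbut-2-enyl)benzene-1,3-diol | CC(C)=CCc1c(O)cccc1O | intermediate
20 | 2-(3-methylbut-2-enyl)-3-(triisopropylsilyloxy)phenol | CC(C)=CCc1c(O)cccc1O[Si](C(C)C)(C(C)C)C(C)C | intermediate
21 | sodium 2-(3-methylbut-2-enyl)-3-(triisopropylsilyloxy)phenolate | [Na+].CC(C)=CCc1c([O-])cccc1O[Si](C(C)C)(C(C)C)C(C)C | intermediate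
22 | O-[2-(3-methylbut-2-enyl)-3-(triisopropylsilyloxy)phenyl]hydroxylamine | CC(C)=CCc1c(ON)cccc1O[Si](C(C)C)(C(C)C)C(C)C | intermediate
23 | 3,3-dimethoxy-1-[5-(3-methylbut-2-enyl)-2,4-bis(triisopropylsilyloxy)phenyl]propan-1-one O-[2-(3-methylbut-2-enyl)-3-(triisopropylsilyloxy)phenyl]oxime (E/Z mixture) | COC(OC)CC(=NOc1cccc(O[Si](C(C)C)(C(C)C)C(C)C)c1CC=C(C)C)c1cc(CC=C(C)C)c(O[Si](C(C)C)(C(C)C)C(C)C)cc1O[Si](C(C)C)(C(C)C)C(C)C | intermediate
24 | 2,2,2-trifluoro-N-{3,3-dimethoxy-1-[5-(3-methylbut-2-enyl)-2,4-bis(triisopropylsilyloxy)phenyl]prop-1-enyl}-N-[2-(3-methylbut-2-enyl)-3-(triisopropylsilyloxy)phenoxy]acetamide (alkene geometry undefined) | COC(OC)C=C(N(Oc1cccc(O[Si](C(C)C)(C(C)C)C(C)C)c1CC=C(C)C)C(=O)C(F)(F)F)c1cc(CC=C(C)C)c(O[Si](C(C)C)(C(C)C)C(C)C)cc1O[Si](C(C)C)(C(C)C)C(C)C | intermediate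
25 | 2,2,2-trifluoro-N-{3-(dimethoxymethyl)-7-(3-methylbut-2-enyl)-2-[5-(3-methylbut-2-enyl)-2,4-bis(triisopropylsilyloxy)phenyl]-6-(triisopropylsilyloxy)-2,3-dihydro-1-benzofuran-2-yl}acetamide (racemic; diastereomer mixture) | COC(OC)C1c2ccc(O[Si](C(C)C)(C(C)C)C(C)C)c(CC=C(C)C)c2OC1(NC(=O)C(F)(F)F)c1cc(CC=C(C)C)c(O[Si](C(C)C)(C(C)C)C(C)C)cc1O[Si](C(C)C)(C(C)C)C(C)C | intermediate
26 | 3-(dimethoxymethyl)-7-(3-methylbut-2-enyl)-2-[5-(3-methylbut-2-enyl)-2,4-bis(triisopropylsilyloxy)phenyl]-6-(triisopropylsilyloxy)-1-benzofuran | COC(OC)c1c(-c2cc(CC=C(C)C)c(O[Si](C(C)C)(C(C)C)C(C)C)cc2O[Si](C(C)C)(C(C)C)C(C)C)oc2c(CC=C(C)C)c(O[Si](C(C)C)(C(C)C)C(C)C)ccc12 | intermediate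
27 | 4-[3-(dimethoxymethyl)-6-hydroxy-7-(3-methylbut-2-enyl)-1-benzofuran-2-yl]-6-(3-methylbut-2-enyl)benzene-1,3-diol | COC(OC)c1c(-c2cc(CC=C(C)C)c(O)cc2O)oc2c(CC=C(C)C)c(O)ccc12 | intermediate
28 | eryvarin Q, 2-[2,4-dihydroxy-5-(3-methylbut-2-enyl)phenyl]-6-hydroxy-7-(3-methylbut-2-enyl)-1-benzofuran-3-carbaldehyde | CC(C)=CCc1cc(-c2oc3c(CC=C(C)C)c(O)ccc3c2C=O)c(O)cc1O | target

## Step count and least certain steps

Total: 14 steps. Longest linear sequence: 9 steps (steps 1–6, then 12–14). The ring A branch (steps 7–11) has 5 steps and joins at step 12.

**Step 4 (key step).** Most likely problem: slow cycloaddition at the alkyl-substituted diene terminus, so that hydrolysis of the diene, oligomerisation of the ynone, or open-chain Michael addition without ring closure competes. Fallback with a different way of fixing the C5' substituent: starting from 15, Nencki C-acetylation (AcOH, ZnCl2, 140 °C) would give 1-(2,4-dihydroxyphenyl)ethanone F1. Bromination para to the chelated hydroxyl (N-bromosuccinimide, MeCN, 0 °C) would give 1-(5-bromo-2,4-dihydroxyphenyl)ethanone F2. Silylation as in step 5 would give 1-[5-bromo-2,4-bis(triisopropylsilyloxy)phenyl]ethanone F3. Stille coupling with tributyl(3-methylbut-2-enyl)stannane (Pd(PPh3)4, DMF, 90 °C) would then join the route at 12.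

**Step 12.** Most likely problem: slow condensation at the crowded ketone, which gives time for β-elimination of methanol from the keto acetal or for decomposition of the aryloxyamine by N–O cleavage. Fallback that postpones the formyl carbon: starting from 12 and 22, acid-catalysed condensation (HCl cat., EtOH), possible because no acetal is present, would give the methyl ketoxime ether 1-[5-(3-methylbut-2-enyl)-2,4-bis(triisopropylsilyloxy)phenyl]ethanone O-[2-(3-methylbut-2-enyl)-3-(triisopropylsilyloxy)phenyl]oxime F4. The rearrangement of step 13 would give the 3-unsubstituted benzofuran 7-(3-methylbut-2-enyl)-2-[5-(3-methylbut-2-enyl)-2,4-bis(triisopropylsilyloxy)phenyl]-6-(triisopropylsilyloxy)-1-benzofuran F5. Vilsmeier–Haack formylation at C3 (POCl3, DMF, 0 °C → rt; aq. NaOAc) would give the silylated aldehyde 7-(3-methylbut-2-enyl)-2-[5-(3-methylbut-2-enyl)-2,4-bis(triisopropylsilyloxy)phenyl]-6-(triisopropylsilyloxy)-1-benzofuran-3-carbaldehyde F6. Fluoride desilylation (Bu4NF, AcOH) would come back to the route at 28.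

**Step 11.** Most likely problem: attack of the hindered phenoxide at sulfur instead of nitrogen (O-sulfonylation), together with decomposition of the aminating agent. Fallback by C–O cross-coupling: starting from 20, triflation ((CF3SO2)2O, pyridine) would give 2-(3-methylbut-2-enyl)-3-(triisopropylsilyloxy)phenyl trifluoromethanesulfonate F7. Palladium-catalysed O-arylation of ethyl N-hydroxyacetimidate ([Pd(allyl)Cl]2, a bulky biaryl di-tert-butylphosphine, Cs2CO3, toluene, 65 °C) would give ethyl N-[2-(3-methylbut-2-enyl)-3-(triisopropylsilyloxy)phenoxy]ethanimidate F8. Cold aqueous HCl in dioxane followed by NaHCO3 would release 22.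

**Step 6.** Most likely problem: further enol silylation of the product and loss of methanol to a β-methoxy enone, or incomplete C–C bond formation. Fallback by amide-acetal condensation: starting from 12, heating with N,N-dimethylformamide dimethyl acetal (110 °C) would give the enaminone (2E)-3-(dimethylamino)-1-[5-(3-methylbut-2-enyl)-2,4-bis(triisopropylsilyloxy)phenyl]prop-2-en-1-one F9. Brief treatment with anhydrous HCl in MeOH at 0 °C would exchange the amine for two methoxy groups and return to the route at 14.

**Step 9.** Most likely problem: acid-catalysed addition of a freed phenol to the prenyl alkene (chroman formation) before both acetals are cleaved. Fallback with more labile directing groups: starting from 15, 3,4-dihydro-2H-pyran with pyridinium p-toluenesulfonate in CH2Cl2 would give 1,3-bis(oxan-2-yloxy)benzene F10 (diastereomer mixture). Lithiation and copper-catalysed prenylation as in step 8 would give 2-(3-methylbut-2-enyl)-1,3-bis(oxan-2-yloxy)benzene F11 (diastereomer mixture). Pyridinium p-toluenesulfonate in MeOH at 40 °C would release 19.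

## Further compounds

F1 | step 4 | 1-(2,4-dihydroxyphenyl)ethanone | CC(=O)c1ccc(O)cc1O
F2 | step 4 | 1-(5-bromo-2,4-dihydroxyphenyl)ethanone | CC(=O)c1cc(Br)c(O)cc1O
F3 | step 4 | 1-[5-bromo-2,4-bis(triisopropylsilyloxy)phenyl]ethanone | CC(=O)c1cc(Br)c(O[Si](C(C)C)(C(C)C)C(C)C)cc1O[Si](C(C)C)(C(C)C)C(C)C
F4 | step 12 | 1-[5-(3-methylbut-2-enyl)-2,4-bis(triisopropylsilyloxy)phenyl]ethanone O-[2-(3-methylbut-2-enyl)-3-(triisopropylsilyloxy)phenyl]oxime (E/Z mixture) | CC(=NOc1cccc(O[Si](C(C)C)(C(C)C)C(C)C)c1CC=C(C)C)c1cc(CC=C(C)C)c(O[Si](C(C)C)(C(C)C)C(C)C)cc1O[Si](C(C)C)(C(C)C)C(C)C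
F5 | step 12 | 7-(3-methylbut-2-enyl)-2-[5-(3-methylbut-2-enyl)-2,4-bis(triisopropylsilyloxy)phenyl]-6-(triisopropylsilyloxy)-1-benzofuran | CC(C)=CCc1cc(-c2cc3ccc(O[Si](C(C)C)(C(C)C)C(C)C)c(CC=C(C)C)c3o2)c(O[Si](C(C)C)(C(C)C)C(C)C)cc1O[Si](C(C)C)(C(C)C)C(C)C
F6 | step 12 | 7-(3-methylbut-2-enyl)-2-[5-(3-methylbut-2-enyl)-2,4-bis(triisopropylsilyloxy)phenyl]-6-(triisopropylsilyloxy)-1-benzofuran-3-carbaldehyde | O=Cc1c(-c2cc(CC=C(C)C)c(O[Si](C(C)C)(C(C)C)C(C)C)cc2O[Si](C(C)C)(C(C)C)C(C)C)oc2c(CC=C(C)C)c(O[Si](C(C)C)(C(C)C)C(C)C)ccc12
F7 | step 11 | 2-(3-methylbut-2-enyl)-3-(triisopropylsilyloxy)phenyl trifluoromethanesulfonate | CC(C)=CCc1c(OS(=O)(=O)C(F)(F)F)cccc1O[Si](C(C)C)(C(C)C)C(C)C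
F8 | step 11 | ethyl N-[2-(3-methylbut-2-enyl)-3-(triisopropylsilyloxy)phenoxy]ethanimidate | CCOC(C)=NOc1cccc(O[Si](C(C)C)(C(C)C)C(C)C)c1CC=C(C)C
F9 | step 6 | (2E)-3-(dimethylamino)-1-[5-(3-methylbut-2-enyl)-2,4-bis(triisopropylsilyloxy)phenyl]prop-2-en-1-one | CN(C)/C=C/C(=O)c1cc(CC=C(C)C)c(O[Si](C(C)C)(C(C)C)C(C)C)cc1O[Si](C(C)C)(C(C)C)C(C)C
F10 | step 9 | 1,3-bis(oxan-2-yloxy)benzene (diastereomer mixture) | c1cc(OC2CCCCO2)cc(OC2CCCCO2)c1
F11 | step 9 | 2-(3-methylbut-2-enyl)-1,3-bis(oxan-2-yloxy)benzene (diastereomer mixture) | CC(C)=CCc1c(OC2CCCCO2)cccc1OC1CCCCO1
A1 | alternative 1 | 3-(dimethoxymethyl)-7-(3-methylbut-2-enyl)-2-[5-(3-methylbut-2-enyl)-2,4-bis(triisopropylsilyloxy)phenyl]-6-(triisopropylsilyloxy)-1-benzofuran | COC(OC)c1c(-c2cc(CC=C(C)C)c(O[Si](C(C)C)(C(C)C)C(C)C)cc2O[Si](C(C)C)(C(C)C)C(C)C)oc2c(CC=C(C)C)c(O[Si](C(C)C)(C(C)C)C(C)C)ccc12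
A2 | alternative 1 | 3,3-dimethoxy-1-[5-(3-methylbut-2-enyl)-2,4-bis(triisopropylsilyloxy)phenyl]propan-1-one O-[2-(3-methylbut-2-enyl)-3-(triisopropylsilyloxy)phenyl]oxime | COC(OC)CC(=NOc1cccc(O[Si](C(C)C)(C(C)C)C(C)C)c1CC=C(C)C)c1cc(CC=C(C)C)c(O[Si](C(C)C)(C(C)C)C(C)C)cc1O[Si](C(C)C)(C(C)C)C(C)C
A3 | alternative 1 | 1-(2,4-dihydroxyphenyl)ethanone | CC(=O)c1ccc(O)cc1O
A4 | alternative 2 | methyl 5-(3-methylbut-2-enyl)-2,4-dioxocyclohexane-1-carboxylate (racemic; diastereomer mixture) | COC(=O)C1CC(CC=C(C)C)C(=O)CC1=O
A5 | alternative 2 | methyl 5-methyl-2-methylidenehex-4-enoate (methyl 2-prenylacrylate) | COC(=O)C(=C)CC=C(C)C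
A6 | alternative 2 | methyl 2,4-dihydroxy-5-(3-methylbut-2-enyl)benzoate | COC(=O)c1cc(CC=C(C)C)c(O)cc1O
A7 | alternative 3 | 1-[2,4-dihydroxy-3-(3-methylbut-2-enyl)phenyl]-2,2-dimethoxyethanone | COC(OC)C(=O)c1ccc(O)c(CC=C(C)C)c1O
A8 | alternative 3 | 1-methoxy-2-(3-methylbut-2-enyl)-1,3-bis(trimethylsilyloxy)buta-1,3-diene | COC(O[Si](C)(C)C)=C(CC=C(C)C)C(=C)O[Si](C)(C)C
A9 | alternative 3 | 1,1-dimethoxybut-3-yn-2-one | COC(OC)C(=O)C#C
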